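**Strategy.** Ring C is opened at O1–C2, and its C2–C3–C4 chain, oxygenated at both ends, is treated as a masked 3,5-diarylisoxazole and cut at C3–C4. One nitrile oxide–alkyne (3+2) cycloaddition then forms the C3–C4 and O–C2 bonds and unites rings A and B with the correct oxidation level at C2 and C4. The step exploits C4a of ring A, which lies between the oxygen-bearing carbons C5 and C8a: the two ortho oxygens make the dipole at C4 persistent. The precursors are 2-benzyloxy-4,5,6-trimethoxybenzonitrile oxide, generated from its aldoxime without halogen, and 2-benzyloxy-5-ethynyl-1,3-dimethoxybenzene. Hydrogenolysis and aqueous acid finish the flavone.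

Key step: step 6

Remark: flavone numbering (O1, C2, C3, C4, C4a, C5 to C8, C8a) is used for the target; the aldoxime is drawn as its E isomer, and either isomer would give the same nitrile oxide.

**Route**

Step 1
Reactants: 1 3,4,5-trimethoxyphenol
Product: 3 2-hydroxy-4,5,6-trimethoxybenzaldehyde, via iminium dichlorophosphate 2 (not isolated)
Conditions: POCl3, DMF, 0 °C → rt; then H2O, 50 °C
Reagents that add atoms: N,N-dimethylformamide, CN(C)C=O; water, O
Why: Vilsmeier–Haack formylation, in which the chloroiminium electrophile should attack one of the two equivalent free ring positions (each ortho to the hydroxyl and ortho or para to methoxy groups) and aqueous hydrolysis of iminium 2 should release the hydrogen-bonded aldehyde, any O-formate being cleaved in the same work-up.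

Step 2
Reactants: 3 2-hydroxy-4,5,6-trimethoxybenzaldehyde
Product: 4 2-benzyloxy-4,5,6-trimethoxybenzaldehyde
Conditions: BnBr, K2CO3, DMF, 60 °C
Reagents that add atoms: benzyl bromide, BrCc1ccccc1
Why: Williamson ether synthesis, in which the phenoxide formed with K2CO3 should displace bromide by an SN2 reaction, the phenol being the only acidic and nucleophilic site.

Step 3
Reactants: 4 2-benzyloxy-4,5,6-trimethoxybenzaldehyde
Product: 5 (E)-2-benzyloxy-4,5,6-trimethoxybenzaldehyde oxime
Conditions: NH2OH·HCl, NaOAc, EtOH/H2O, 70 °C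
Reagents that add atoms: hydroxylamine hydrochloride, Cl.NO
Why: Oxime condensation, in which hydroxylamine freed by NaOAc should add to the aldehyde and lose water, the benzyl and methyl ethers being inert under these buffered conditions.

Step 4
Reactants: 6 syringaldehyde (4-hydroxy-3,5-dimethoxybenzaldehyde)
Product: 7 4-benzyloxy-3,5-dimethoxybenzaldehyde
Conditions: BnBr, K2CO3, DMF, 60 °C
Reagents that add atoms: benzyl bromide, BrCc1ccccc1
Why: Williamson ether synthesis on the acidic para-formyl phenol, which should proceed cleanly because the aldehyde has no enolisable position and is stable to K2CO3.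

Step 5
Reactants: 7 4-benzyloxy-3,5-dimethoxybenzaldehyde
Product: 8 2-benzyloxy-5-ethynyl-1,3-dimethoxybenzene
Conditions: dimethyl (1-diazo-2-oxopropyl)phosphonate, K2CO3, MeOH, 0 °C → rt
Reagents that add atoms: dimethyl (1-diazo-2-oxopropyl)phosphonate, COP(=O)(OC)C(=[N+]=[N-])C(C)=O
Why: Seyferth–Gilbert homologation in its Ohira–Bestmann form, in which methanolysis frees the diazomethylphosphonate anion, olefination of the non-enolisable aldehyde gives a diazoalkene, and loss of N2 with 1,2-hydrogen shift should deliver the terminal alkyne under conditions that leave the aryl ethers untouched.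

Step 6
Reactants: 5 (E)-2-benzyloxy-4,5,6-trimethoxybenzaldehyde oxime; 8 2-benzyloxy-5-ethynyl-1,3-dimethoxybenzene
Product: 10 3-(2-benzyloxy-4,5,6-trimethoxyphenyl)-5-(4-benzyloxy-3,5-dimethoxyphenyl)isoxazole, via nitrile oxide 9 (not isolated)
Conditions: PhI(OAc)2, TFA (cat.), MeOH/CH2Cl2, 0 °C; then 8, rt → 50 °C
Reagents that add atoms: none
Why: PhI(OAc)2 should dehydrogenate the aldoxime to nitrile oxide 9 without the electrophilic chlorine that could attack the one free C–H of the electron-rich ring A, and 9 should then add to alkyne 8 in a concerted, asynchronous six-electron (3+2) cycloaddition (Huisgen 1,3-dipolar cycloaddition) that forms the future C3–C4 bond and the O–C2 bond in one event. The closest known reaction type is the cycloaddition of aryl nitrile oxides to terminal alkynes giving 3,5-disubstituted isoxazoles. The one ring closed is the five-membered isoxazole, and it is closed by the cycloaddition itself, the carbon and oxygen ends of the C–N–O dipole bonding to the two alkyne carbons, not by a separate cyclisation. No stereocentre is created. The step needs regioselectivity for the 3,5- over the 3,4-diaryl isomer and chemoselectivity for cycloaddition over dimerisation to the furoxan: the first should be secured by the terminal alkyne, whose unsubstituted carbon bonds to the hindered dipole carbon for steric and frontier-orbital reasons, and the second by the benzyloxy and methoxy groups flanking the dipole, which should keep 9 alive while the electron-rich alkyne reacts on gentle warming.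

Step 7
Reactants: 10 3-(2-benzyloxy-4,5,6-trimethoxyphenyl)-5-(4-benzyloxy-3,5-dimethoxyphenyl)isoxazole
Product: 11 (Z)-3-amino-3-(2-hydroxy-4,5,6-trimethoxyphenyl)-1-(4-hydroxy-3,5-dimethoxyphenyl)prop-2-en-1-one
Conditions: H2 (1 atm), 10% Pd/C, EtOAc/EtOH, rt
Reagents that add atoms: none
Why: Catalytic hydrogenolysis should cleave both benzylic C–O bonds and the weak isoxazole N–O bond (reductive opening of an isoxazole to a β-enaminone), and should stop at the vinylogous amide, which resists further reduction and is held in the Z geometry by its N–H···O=C hydrogen bond.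

Step 8
Reactants: 11 (Z)-3-amino-3-(2-hydroxy-4,5,6-trimethoxyphenyl)-1-(4-hydroxy-3,5-dimethoxyphenyl)prop-2-en-1-one
Product: 13 ageconyflavone C (2-(4-hydroxy-3,5-dimethoxyphenyl)-5,6,7-trimethoxy-4H-chromen-4-one), via 4-aminoflavylium chloride 12 (not isolated)
Conditions: 2 M aq. HCl, EtOH, 80 °C
Reagents that add atoms: water, O
Why: Acid-catalysed cyclodehydration, in which the ring A phenol should add to the protonated carbonyl carbon C2 (6-exo-trig) and lose water to give the 4-aminobenzopyrylium salt 12, whose C4 is then hydrolysed by water to the C4 carbonyl with loss of ammonium chloride (flavone imine hydrolysis), under conditions too mild to cleave the aryl methyl ethers.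

**Compound list**

1 | 3,4,5-trimethoxyphenol | COc1cc(O)cc(OC)c1OC | starting material
2 | N-[(2-hydroxy-4,5,6-trimethoxyphenyl)methylidene]-N-methylmethanaminium dichlorophosphate | COc1cc(O)c(C=[N+](C)C)c(OC)c1OC.[O-]P(=O)(Cl)Cl | intermediate (not isolated)
3 | 2-hydroxy-4,5,6-trimethoxybenzaldehyde | COc1cc(O)c(C=O)c(OC)c1OC | intermediate
4 | 2-benzyloxy-4,5,6-trimethoxybenzaldehyde | COc1cc(OCc2ccccc2)c(C=O)c(OC)c1OC | intermediate
5 | (E)-2-benzyloxy-4,5,6-trimethoxybenzaldehyde oxime | COc1cc(OCc2ccccc2)c(/C=N/O)c(OC)c1OC | intermediate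
6 | syringaldehyde (4-hydroxy-3,5-dimethoxybenzaldehyde) | COc1cc(C=O)cc(OC)c1O | starting material
7 | 4-benzyloxy-3,5-dimethoxybenzaldehyde | COc1cc(C=O)cc(OC)c1OCc1ccccc1 | intermediate
8 | 2-benzyloxy-5-ethynyl-1,3-dimethoxybenzene | C#Cc1cc(OC)c(OCc2ccccc2)c(OC)c1 | intermediate
9 | 2-benzyloxy-4,5,6-trimethoxybenzonitrile oxide | COc1cc(OCc2ccccc2)c(C#[N+][O-])c(OC)c1OC | intermediate (not isolated)
10 | 3-(2-benzyloxy-4,5,6-trimethoxyphenyl)-5-(4-benzyloxy-3,5-dimethoxyphenyl)isoxazole | COc1cc(OCc2ccccc2)c(-c2cc(-c3cc(OC)c(OCc4ccccc4)c(OC)c3)on2)c(OC)c1OC | intermediate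
11 | (Z)-3-amino-3-(2-hydroxy-4,5,6-trimethoxyphenyl)-1-(4-hydroxy-3,5-dimethoxyphenyl)prop-2-en-1-one | COc1cc(O)c(/C(N)=C/C(=O)c2cc(OC)c(O)c(OC)c2)c(OC)c1OC | intermediate
12 | 4-amino-2-(4-hydroxy-3,5-dimethoxyphenyl)-5,6,7-trimethoxychromenylium chloride | COc1cc(-c2cc(N)c3c(OC)c(OC)c(OC)cc3[o+]2)cc(OC)c1O.[Cl-] | intermediate (not isolated)
13 | ageconyflavone C, 2-(4-hydroxy-3,5-dimethoxyphenyl)-5,6,7-trimethoxy-4H-chromen-4-one | COc1cc(-c2cc(=O)c3c(OC)c(OC)c(OC)cc3o2)cc(OC)c1O | target

**Step count**

Total steps: 8. Longest linear sequence: 6 steps (steps 1, 2, 3, 6, 7, 8, from 3,4,5-trimethoxyphenol).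

**Steps most likely to fail**

Step 6. The cycloaddition of a hindered, electron-rich dipole with an electron-rich alkyne may be slower than loss of the nitrile oxide (dimerisation to the furoxan, addition of methanol, rearrangement to the isocyanate on heating), or the trivalent-iodine oxidant may attack the electron-rich rings. The fallback gives up the dipole and forms the same C3–C4 bond by acetylide addition; it sets out from aldehyde 4 and alkyne 8 and comes back to the route at target 13. Alkyne 8 would be lithiated (n-BuLi, THF, −78 °C) and added to aldehyde 4 to give racemic 1-(2-benzyloxy-4,5,6-trimethoxyphenyl)-3-(4-benzyloxy-3,5-dimethoxyphenyl)prop-2-yn-1-ol F1. Oxidation with MnO2 in CH2Cl2 should give the ynone 1-(2-benzyloxy-4,5,6-trimethoxyphenyl)-3-(4-benzyloxy-3,5-dimethoxyphenyl)prop-2-yn-1-one F2. Conjugate addition of Et2NH in EtOH should give (E)-1-(2-benzyloxy-4,5,6-trimethoxyphenyl)-3-(4-benzyloxy-3,5-dimethoxyphenyl)-3-(diethylamino)prop-2-en-1-one F3. Hydrogenolysis (H2, Pd/C, EtOAc/EtOH) should remove both benzyl groups to give (E)-3-(diethylamino)-1-(2-hydroxy-4,5,6-trimethoxyphenyl)-3-(4-hydroxy-3,5-dimethoxyphenyl)prop-2-en-1-one F4. Warming F4 in ethanolic HCl should close ring C by addition of the ring A phenol to C2 and loss of diethylamine, giving 13.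

Step 7. Hydrogenolysis may strip the benzyl ethers but stall before the N–O bond is cleaved, or the amine product may slow the catalyst so that mixtures of partly reduced material result. The fallback separates the two tasks and uses a metal carbonyl for the N–O bond; it sets out from isoxazole 10 and comes back at enaminone 11. Treatment of 10 with Mo(CO)6 in MeCN/H2O at 80 °C should cleave only the N–O bond and give (Z)-3-amino-3-(2-benzyloxy-4,5,6-trimethoxyphenyl)-1-(4-benzyloxy-3,5-dimethoxyphenyl)prop-2-en-1-one F5. Hydrogenolysis of F5 (H2, Pd/C, EtOAc/EtOH), now only an O-debenzylation, should then give 11.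

Step 8. Ring closure may outrun loss of nitrogen, so that material rests as the stabilised 4-aminobenzopyrylium salt, and forcing its hydrolysis in hot mineral acid risks cleavage of the C5 methyl ether peri to the carbonyl. The fallback reverses the order of events, removing nitrogen before the ring is closed; it sets out from enaminone 11 and comes back at target 13. Cold, dilute aqueous acid (1 M aq. HCl, THF, rt) should hydrolyse the enaminone to 1-(2-hydroxy-4,5,6-trimethoxyphenyl)-3-(4-hydroxy-3,5-dimethoxyphenyl)propane-1,3-dione F6. This isolated diketone would then be closed by the classical cyclodehydration of 2-hydroxyaryl 1,3-diketones with a sulfonic acid resin that has no nucleophilic counter-ion (Amberlyst 15, i-PrOH, reflux), giving 13.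

**Further compounds**

F1 | step 6 | racemic 1-(2-benzyloxy-4,5,6-trimethoxyphenyl)-3-(4-benzyloxy-3,5-dimethoxyphenyl)prop-2-yn-1-ol | COc1cc(OCc2ccccc2)c(C(O)C#Cc2cc(OC)c(OCc3ccccc3)c(OC)c2)c(OC)c1OC
F2 | step 6 | 1-(2-benzyloxy-4,5,6-trimethoxyphenyl)-3-(4-benzyloxy-3,5-dimethoxyphenyl)prop-2-yn-1-one | COc1cc(OCc2ccccc2)c(C(=O)C#Cc2cc(OC)c(OCc3ccccc3)c(OC)c2)c(OC)c1OC
F3 | step 6 | (E)-1-(2-benzyloxy-4,5,6-trimethoxyphenyl)-3-(4-benzyloxy-3,5-dimethoxyphenyl)-3-(diethylamino)prop-2-en-1-one | CCN(CC)/C(=C/C(=O)c1c(OCc2ccccc2)cc(OC)c(OC)c1OC)c1cc(OC)c(OCc2ccccc2)c(OC)c1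
F4 | step 6 | (E)-3-(diethylamino)-1-(2-hydroxy-4,5,6-trimethoxyphenyl)-3-(4-hydroxy-3,5-dimethoxyphenyl)prop-2-en-1-one | CCN(CC)/C(=C/C(=O)c1c(O)cc(OC)c(OC)c1OC)c1cc(OC)c(O)c(OC)c1
F5 | step 7 | (Z)-3-amino-3-(2-benzyloxy-4,5,6-trimethoxyphenyl)-1-(4-benzyloxy-3,5-dimethoxyphenyl)prop-2-en-1-one | COc1cc(OCc2ccccc2)c(/C(N)=C/C(=O)c2cc(OC)c(OCc3ccccc3)c(OC)c2)c(OC)c1OC
F6 | step 8 | 1-(2-hydroxy-4,5,6-trimethoxyphenyl)-3-(4-hydroxy-3,5-dimethoxyphenyl)propane-1,3-dione | COc1cc(O)c(C(=O)CC(=O)c2cc(OC)c(O)c(OC)c2)c(OC)c1OC
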